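## Structural features

The target is a resveratrol trimer built on a dibenzo-fused cycloheptene: ring B (carbons b1–b6) and ring C (c1–c6) are joined on one side through the sp3 carbon C5 (b6–C5–c1) and on the other through the double bond C10=C11, where C10 is bound to c6 and carries a 4-hydroxyphenyl group and C11 is a CH bound to b1. A trans-2-aryl-2,3-dihydrofuran is fused to each benzene ring: on ring B it consists of b5–O, Cα (4-hydroxyphenyl), C5 and b6, so that C5 belongs to both the furan and the seven-membered ring; on ring C it consists of c5–O, C2″ (4-hydroxyphenyl), C3″ (3,5-dihydroxyphenyl) and c4, while b3 and c3 carry free hydroxyls. The four stereocentres form two adjacent pairs, C5 (S)/Cα (S) and C2″ (R)/C3″ (R), each trans; the pairs are separated by ring C, so neither can steer the other and each needs its own absolute control. Fragile elements are the seven phenols, the electron-rich triarylethylene and above all the benzylic C–O bonds at Cα and C2″, which ionise in acid because each carbon bears a para-oxygenated aryl group; this allows cis-to-trans equilibration but endangers the rings during deprotection. The real difficulty is the cycloheptene: its aryl group must sit on C10 and not on C11, C11 must be attached to b1 (meta to both oxygens of ring B and so closed to electrophilic ring closure), and ring C must be entered at c6 and not at c2 while its two oxygens are kept apart. The key step uses the fact that C10 and C11 bridge c6 and b1 on the same side of the double bond: an aryl–palladium bond at c6 adds syn across an arylalkyne, and the vinylpalladium so formed, held beside b1–H by the rigid 3-aryl-2,3-dihydrobenzofuran, closes the ring through that C–H bond.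

## Logic of the disconnections

30 ⇒ 29. The seven aryl O–CH3 bonds are cut last. Methyl ethers are the one phenol protection that passes through Grignard, carbene, palladium and acid steps alike, and they leave a single deprotection. The price is that the dealkylation of 29 has to spare two acid-labile benzylic ethers.

29 ⇒ 26. The C2″–C3″ bond is cut, which opens the ring C dihydrofuran to a diaryl ketone hydrazone with a 4-methoxybenzyl ether on c5–O. Both stereocentres of this furan then come from one catalyst-controlled C–H insertion (through 27 and 28) followed by acid equilibration. The forward step must prefer the benzylic C–H bond to the methoxy group on c3, must be ruled by the catalyst and not by the remote centres, and must leave the first furan trans.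

26 ⇒ 25 ⇒ 24 ⇒ 21 + 22. The C=N bond and then the bond between the carbinol carbon and the dimethoxyphenyl ring are cut. Aryl Grignard addition to an aldehyde followed by oxidation is the most dependable entry to a ketone flanked by two ortho ethers, and it brings the resorcinol ring in from a commercial bromide (through 23). The demand lies in condensing hydrazine with the crowded carbonyl of 25.

21 ⇒ 20 + 7 and 20 ⇒ 19. The benzylic O–C bond and the c4–CHO bond are cut. With c5–OH as the only free phenol and c6 occupied, magnesium-mediated formylation can only go to c4. This removes every regiochemical question but requires that c5–O has travelled under a group orthogonal to the four methyl ethers of 19.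

19 ⇒ 18 ⇒ 17. The O–isopropyl bond and the C11–Si bond are cut. The isopropyl ether is that orthogonal group, and silicon exists only to orient the alkyne one step earlier. The forward steps need BCl3 to tell a secondary alkyl ether from methyl ethers, and a protic acid that takes silicon off C11 without opening the dihydrofuran.

17 ⇒ 15 + 16. The bonds c6–C10 and C11–b1 are cut, which removes the two-carbon bridge as a commercial alkyne and leaves a 3-aryl-2,3-dihydrobenzofuran with iodine on c6. This is the largest simplification of the plan: the seven-membered ring, the placing of the aryl group on C10 and the entry into ring C at c6 are settled together, and b1 needs no prior functional group. The forward step must insert the alkyne in one orientation and then functionalise b1–H through an eight-membered palladacycle. The oxygen on c5, ortho to the iodide, must therefore carry no C–H bond that palladium could arylate, which is why 15 bears an isopropyl and not a benzyl ether.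

15 ⇒ 12. The C5–Cα bond is cut. Donor–donor carbene insertion into the 4-methoxybenzyl ether (through 13 and 14) sets C5 by catalyst control and lets Cα follow by equilibration, so the whole dihydrofuran comes from an achiral hydrazone. The iodide ortho to the carbene carbon has to be tolerated.

12 ⇒ 11 ⇒ 10 ⇒ 5 + 8. The C=N bond and then the bond between the carbinol carbon and b6 are cut. The Grignard reagent 9 made from 8 already carries the 4-methoxybenzyl ether, so no hindered phenol has to be alkylated later. It must add to the aldehyde of 5 faster than it exchanges with the aryl iodide.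

8 ⇒ 6 + 7 and 5 ⇒ 3 ⇒ 2 ⇒ 1. A simple O-alkylation gives 8. In 5 the O–isopropyl bond, the c6–I bond and the O–acetyl bond of 2 are cut. Iodine has to enter ortho to the oxygen that later becomes the furan oxygen, not ortho to the methoxy group. This is arranged by iodinating 2, in which c5–O is acylated and the methoxy group is the only strong donor and directs para. The acetyl group is then exchanged for isopropyl through 4.

## Other disconnections considered

Alternative 1: The cuts are C5–b6 (ring B dihydrofuran) and c6–C10 (seven-membered ring). In the forward direction acid would ionise the C5 carbinol of the aryl ether A2. Carbon b6, ortho to the ether oxygen and para to the methoxy group, would capture the cation and close the dihydrofuran. The alkyne on b1 would then be protonated at C11 and attacked at C10 by c6 of the resorcinol ring (7-endo-dig) to give A1.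
- In favour: two rings, two C–C bonds and the C5 centre come from one flask, by reaction types (Friedel–Crafts alkylation, alkyne hydroarylation) that are established, whereas the palladium sequence of the chosen plan is not. On precedent and on step count at the core stage this alternative is the better one. Carbon b1 carries the alkyne from the outset, so the unreactive b1–H bond is never touched, an equal answer to the same problem.
- Against: the C5 cation gets no help from ring C (both oxygens meta) and sits next to a migration-prone aryl group on Cα, hence the pivalate. C5 is set by substrate control only, 6-exo attack at C11 competes with the 7-endo mode, and Cα must first be made enantioenriched in an acyclic ether.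
- Above all, A1 emerges with ring C as a symmetrical free resorcinol. The choice of which oxygen becomes the furan oxygen is postponed to a stage where the two hydroxyls differ only in hindrance. In the chosen plan the iodide marks c6 and the isopropyl/methyl pair marks the oxygens from step 3 on.
- Comparison: the alternative is shorter to the core and mechanistically better precedented, but leaves the regiochemistry of ring C open. The chosen plan is longer and rests on an untested C–H step, but every later step is regiochemically unambiguous.

Alternative 2: The cut is b6–C5, made in the forward sense by a 1,2-shift. The flavanone triflate A4 would come from (S)-naringenin A5 by methylation of the 7- and 4′-hydroxyls and triflation of the chelated 5-hydroxyl. With PhI(OAc)2 and H2SO4 in trimethyl orthoformate it would form the enol ether, be iodinated at C3 and let the fused aryl carbon migrate from the ketal carbon to C3 with loss of iodobenzene, contracting the pyranone to the trans dihydrobenzofuran ester A3.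
- In favour: Cα comes from the chiral pool without an asymmetric catalyst, the trans relation follows from the rearrangement, and A3 would be reached in about three steps against eight for 15. The triflate sits exactly on b1, so C11 could be attached by ordinary cross-coupling. On cost, on step count to the ring B furan and on the handling of b1 this alternative is the better one.
- Against: C5 carries a methoxycarbonyl group where the target has ring C. The ester must either be turned into a benzene ring or be replaced in a decarboxylative arylation, in which C5 passes through a radical or organometallic centre and its configuration rests on substrate control alone. The flavanone centre can racemise by reversible ring opening to the chalcone in acid. The triflate lowers the migratory aptitude of the fused ring, so aryl migration from C2 (the isoflavone pathway) and dehydrogenation to the flavone compete.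
- Comparison: A3 delivers the same two stereocentres as 15 but neither ring C nor the bridge. Mechanistically it is known chemistry set against a catalytic asymmetric insertion that is also known, so the two are equal on precedent. In step economy the early gain is likely to be spent on attaching ring C and C10.

Alternative 3: The cut is C2″–C3″. The diaryldiazomethane A7 would lose nitrogen on Rh2(PTAD)4, the carbene would insert into a benzylic C–H bond of the neighbouring 4-methoxybenzyl ether, and acid would equilibrate C2″ to give A6, the heptamethyl ether of the target. A6 and A7 are the same compounds as 29 and 27: this construction is kept in the chosen route as step 17, and the question is only whether it should carry the strategy.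
- In favour: it is a known reaction class, it creates two stereocentres under catalyst control, and as the last C–C bond formation it keeps the synthesis convergent. On precedent it is better than the palladium annulation.
- Against, as the centre of the plan: it solves the easier half of the molecule and says nothing about the cycloheptene, the attachment to b1 or the differentiation of the ring C oxygens, all of which must be in place before A7 can be written.
- Comparison: in structure the two readings end in the same compound, in mechanism the alternative is the safer step, and in step economy they are equal, since steps 12 to 17 are needed either way. The chosen plan puts the weight on the step that decides whether the core can be made at all.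

Key step: step 9

Assumption: Rh2(PTAD)4 is taken to control the C5 configuration of 14 and the C3″ configuration of 28; the sense of induction is to be established on the first run of each insertion.

Locants in the names of 17–27: 1 = Cα, 11b = C5, 4 = b3, 6 = C11, 7 = C10, 8 = c5, 9 = c4, 10 = c3.

## Route

Step 1
Reactants: 1 3-hydroxy-5-methoxybenzaldehyde
Product: 2 3-formyl-5-methoxyphenyl acetate
Conditions: Ac2O, pyridine, DMAP (cat.), CH2Cl2, 0 °C → rt
Reagents that add atoms: acetic anhydride, CC(=O)OC(C)=O
Why: O-Acylation of the phenol; the acetoxy group is a much weaker donor than methoxy, so the next step is directed by the methoxy group alone.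

Step 2
Reactants: 2 3-formyl-5-methoxyphenyl acetate
Product: 3 3-formyl-2-iodo-5-methoxyphenyl acetate
Conditions: NIS, TFA, MeCN, rt
Reagents that add atoms: N-iodosuccinimide, O=C1CCC(=O)N1I
Why: Electrophilic aromatic iodination; attack para to the methoxy group (the carbon between the formyl and acetoxy groups) should dominate, in line with the halogenation of 3-methoxybenzaldehyde para to methoxy and ortho to formyl, the two positions ortho to methoxy being less activated.

Step 3
Reactants: 3 3-formyl-2-iodo-5-methoxyphenyl acetate
Product: 5 2-iodo-5-methoxy-3-(propan-2-yloxy)benzaldehyde, via 3-hydroxy-2-iodo-5-methoxybenzaldehyde 4 (not isolated)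
Conditions: K2CO3, MeOH, rt; evaporate; 2-bromopropane, K2CO3, DMF, 60 °C
Reagents that add atoms: 2-bromopropane, CC(C)Br
Why: Methanolysis of the aryl acetate, then Williamson ether synthesis; the isopropyl ether resists hydrazine, carbenes, acid and palladium, is later removed by BCl3 beside methyl ethers, and unlike a benzyl ether offers no aryl C–H bond to palladium on the neighbouring carbon.

Step 4
Reactants: 6 2-bromo-5-methoxyphenol; 7 4-methoxybenzyl chloride
Product: 8 1-bromo-4-methoxy-2-[(4-methoxybenzyl)oxy]benzene
Conditions: K2CO3, DMF, 60 °C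
Reagents that add atoms: none
Why: Williamson ether synthesis on an unhindered phenoxide; it puts the future Cα and its aryl group in place before the ketone is built.

Step 5
Reactants: 8 1-bromo-4-methoxy-2-[(4-methoxybenzyl)oxy]benzene; 5 2-iodo-5-methoxy-3-(propan-2-yloxy)benzaldehyde
Product: 10 [2-iodo-5-methoxy-3-(propan-2-yloxy)phenyl]{4-methoxy-2-[(4-methoxybenzyl)oxy]phenyl}methanol (racemic), via {4-methoxy-2-[(4-methoxybenzyl)oxy]phenyl}magnesium bromide 9 (not isolated)
Conditions: Mg, I2 (cat.), THF, reflux; then 5, THF, −20 °C → rt; aq. NH4Cl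
Reagents that add atoms: none
Why: Grignard addition to an aldehyde; carbonyl addition is much faster than halogen–magnesium exchange between an arylmagnesium bromide and an aryl iodide at low temperature, and the carbinol centre is removed in step 6.

Step 6
Reactants: 10 [2-iodo-5-methoxy-3-(propan-2-yloxy)phenyl]{4-methoxy-2-[(4-methoxybenzyl)oxy]phenyl}methanol
Product: 11 [2-iodo-5-methoxy-3-(propan-2-yloxy)phenyl]{4-methoxy-2-[(4-methoxybenzyl)oxy]phenyl}methanone
Conditions: Dess–Martin periodinane, CH2Cl2, rt
Reagents that add atoms: none
Why: Dess–Martin oxidation of a benzhydrol under neutral conditions that leave the benzyl ether and the iodide untouched.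

Step 7
Reactants: 11 [2-iodo-5-methoxy-3-(propan-2-yloxy)phenyl]{4-methoxy-2-[(4-methoxybenzyl)oxy]phenyl}methanone
Product: 12 hydrazone of 11 (C=N isomers)
Conditions: N2H4·H2O (excess), AcOH (cat.), EtOH, 90 °C (sealed tube)
Reagents that add atoms: hydrazine (used as hydrate), NN
Why: Condensation of a diaryl ketone with hydrazine; the excess suppresses azine formation and the two ortho substituents slow the reaction but should not block it.

Step 8
Reactants: 12 hydrazone of 11
Product: 15 (2S,3R)-3-[2-iodo-5-methoxy-3-(propan-2-yloxy)phenyl]-6-methoxy-2-(4-methoxyphenyl)-2,3-dihydro-1-benzofuran, via diazo compound 13 (not isolated), via cis-dihydrobenzofuran 14 (not isolated)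
Conditions: MnO2, CH2Cl2, 0 °C, filter; Rh2(PTAD)4 (1 mol %, enantiomer chosen for the C5 configuration of 14), CH2Cl2, −20 °C → rt; then TFA, rt
Reagents that add atoms: none
Why: Dehydrogenation of the hydrazone gives the diaryldiazomethane, whose rhodium carbene inserts into a benzylic C–H bond of the 4-methoxybenzyl ether (1,5-insertion) to form C5–Cα; the chiral carboxylate ligands fix the configuration at C5 and the concerted insertion places the two aryl groups cis. TFA then opens and recloses the Cα–O bond through the 4-methoxybenzylic cation, which inverts Cα only and leads to the more stable trans isomer.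

Step 9
Reactants: 15 (2S,3R)-3-[2-iodo-5-methoxy-3-(propan-2-yloxy)phenyl]-6-methoxy-2-(4-methoxyphenyl)-2,3-dihydro-1-benzofuran; 16 [(4-methoxyphenyl)ethynyl]trimethylsilane
Product: 17 (1S,11bS)-4,10-dimethoxy-1,7-bis(4-methoxyphenyl)-8-(propan-2-yloxy)-6-(trimethylsilyl)-1,11b-dihydrobenzo[6,7]cyclohepta[1,2,3-cd][1]benzofuran
Conditions: Pd(OAc)2 (10 mol %), PCy3·HBF4 (20 mol %), CsOPiv (3 equiv), 16 (2 equiv), DMA, 110 °C
Reagents that add atoms: none
Why: Proposed new method: zerovalent palladium formed from Pd(OAc)2 and PCy3 inserts into the c6–I bond of 15, the arylpalladium adds syn across 16 with the aryl group going to the anisyl-bearing carbon (c6–C10) and palladium to the silyl-bearing carbon, and pivalate-assisted concerted metallation–deprotonation of b1–H followed by reductive elimination forms C11–b1; the closest known reactions are the palladium-catalysed annulation of 2-halobiaryls with alkynes to phenanthrenes and, for the orientation of the silylalkyne, the Larock indole synthesis. The seven-membered ring is closed by C(sp2)–C(sp2) reductive elimination from an eight-membered vinyl(aryl)palladacycle, a formal [5+2] annulation in which c6, c1, C5, b6 and b1 supply five atoms and the alkyne two. No stereocentre is formed: C5 and Cα are spectators whose hydrogens are far too weakly acidic for pivalate, and the double-bond geometry (ring C and ring B cis) follows from the syn carbopalladation. The orientation of insertion is secured by the trimethylsilyl group, which keeps the bulky palladium–phosphine fragment on its own carbon. Site selectivity of the C–H step is secured by the substrate: both carbons ortho to c6 are substituted, so a 1,4-palladium shift onto ring C is impossible, the anisyl ring is trans to palladium and out of reach unless the vinylpalladium isomerises, and b1–H is held next to C11 by the rigid 3-aryldihydrobenzofuran. Direct arylation of b1 before alkyne insertion would give a strained cyclopenta-fused ring and should not compete, and the isopropyl ether removes the facile direct arylation that a benzyl ether ortho to the iodide would undergo under these same conditions.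

Step 10
Reactants: 17 (1S,11bS)-4,10-dimethoxy-1,7-bis(4-methoxyphenyl)-8-(propan-2-yloxy)-6-(trimethylsilyl)-1,11b-dihydrobenzo[6,7]cyclohepta[1,2,3-cd][1]benzofuran
Product: 18 (1S,11bS)-4,10-dimethoxy-1,7-bis(4-methoxyphenyl)-8-(propan-2-yloxy)-1,11b-dihydrobenzo[6,7]cyclohepta[1,2,3-cd][1]benzofuran
Conditions: TFA, CH2Cl2, 0 °C → rt
Reagents that add atoms: none
Why: Protodesilylation of a vinylsilane: protonation at C11 gives a cation at C10 stabilised by silicon (β-effect) and by two aryl groups, and loss of the silyl group restores the double bond; the dihydrofuran was already equilibrated under this acid in step 8 and should stay trans.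

Step 11
Reactants: 18 (1S,11bS)-4,10-dimethoxy-1,7-bis(4-methoxyphenyl)-8-(propan-2-yloxy)-1,11b-dihydrobenzo[6,7]cyclohepta[1,2,3-cd][1]benzofuran
Product: 19 (1S,11bS)-4,10-dimethoxy-1,7-bis(4-methoxyphenyl)-1,11b-dihydrobenzo[6,7]cyclohepta[1,2,3-cd][1]benzofuran-8-ol
Conditions: BCl3, CH2Cl2, −78 → 0 °C
Reagents that add atoms: none
Why: Lewis acid cleavage of an aryl alkyl ether; the secondary isopropyl–oxygen bond ionises far more readily than a methyl–oxygen bond, which gives the selectivity over the four methyl ethers, and the low temperature limits ionisation at Cα.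

Step 12
Reactants: 19 (1S,11bS)-4,10-dimethoxy-1,7-bis(4-methoxyphenyl)-1,11b-dihydrobenzo[6,7]cyclohepta[1,2,3-cd][1]benzofuran-8-ol
Product: 20 (1S,11bS)-8-hydroxy-4,10-dimethoxy-1,7-bis(4-methoxyphenyl)-1,11b-dihydrobenzo[6,7]cyclohepta[1,2,3-cd][1]benzofuran-9-carbaldehyde
Conditions: MgCl2, Et3N, (CH2O)n, MeCN, reflux
Reagents that add atoms: paraformaldehyde (as formaldehyde), C=O
Why: Casnati–Skattebøl ortho-formylation: the magnesium phenoxide delivers formaldehyde to its ortho carbon and a second equivalent oxidises the hydroxymethyl intermediate by hydride transfer; c6 is substituted, so c4 is the only ortho position.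

Step 13
Reactants: 20 (1S,11bS)-8-hydroxy-4,10-dimethoxy-1,7-bis(4-methoxyphenyl)-1,11b-dihydrobenzo[6,7]cyclohepta[1,2,3-cd][1]benzofuran-9-carbaldehyde; 7 4-methoxybenzyl chloride
Product: 21 (1S,11bS)-4,10-dimethoxy-8-[(4-methoxybenzyl)oxy]-1,7-bis(4-methoxyphenyl)-1,11b-dihydrobenzo[6,7]cyclohepta[1,2,3-cd][1]benzofuran-9-carbaldehyde
Conditions: K2CO3, KI (cat.), DMF, 60 °C
Reagents that add atoms: none
Why: Williamson ether synthesis; the chelated, hindered phenol needs a polar solvent and heat, and the benzylic carbon introduced here becomes C2″.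

Step 14
Reactants: 21 (1S,11bS)-4,10-dimethoxy-8-[(4-methoxybenzyl)oxy]-1,7-bis(4-methoxyphenyl)-1,11b-dihydrobenzo[6,7]cyclohepta[1,2,3-cd][1]benzofuran-9-carbaldehyde; 22 1-bromo-3,5-dimethoxybenzene
Product: 24 (3,5-dimethoxyphenyl){(1S,11bS)-4,10-dimethoxy-8-[(4-methoxybenzyl)oxy]-1,7-bis(4-methoxyphenyl)-1,11b-dihydrobenzo[6,7]cyclohepta[1,2,3-cd][1]benzofuran-9-yl}methanol (carbinol epimers), via (3,5-dimethoxyphenyl)magnesium bromide 23 (not isolated)
Conditions: Mg, I2 (cat.), THF, reflux; then 21, THF, −40 → 0 °C; aq. NH4Cl
Reagents that add atoms: none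
Why: Grignard addition to the aldehyde, helped by chelation to the two ortho ethers; both carbinol epimers are carried on because the centre is oxidised in step 15.

Step 15
Reactants: 24 (3,5-dimethoxyphenyl){(1S,11bS)-4,10-dimethoxy-8-[(4-methoxybenzyl)oxy]-1,7-bis(4-methoxyphenyl)-1,11b-dihydrobenzo[6,7]cyclohepta[1,2,3-cd][1]benzofuran-9-yl}methanol
Product: 25 (3,5-dimethoxyphenyl){(1S,11bS)-4,10-dimethoxy-8-[(4-methoxybenzyl)oxy]-1,7-bis(4-methoxyphenyl)-1,11b-dihydrobenzo[6,7]cyclohepta[1,2,3-cd][1]benzofuran-9-yl}methanone
Conditions: Dess–Martin periodinane, CH2Cl2, rt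
Reagents that add atoms: none
Why: Dess–Martin oxidation of a benzhydrol; no free phenol is present and the triarylethylene is inert to the reagent.

Step 16
Reactants: 25 (3,5-dimethoxyphenyl){(1S,11bS)-4,10-dimethoxy-8-[(4-methoxybenzyl)oxy]-1,7-bis(4-methoxyphenyl)-1,11b-dihydrobenzo[6,7]cyclohepta[1,2,3-cd][1]benzofuran-9-yl}methanone
Product: 26 hydrazone of 25 (C=N isomers)
Conditions: N2H4·H2O (excess), AcOH (cat.), EtOH, 100 °C (sealed tube)
Reagents that add atoms: hydrazine (used as hydrate), NN
Why: Condensation of the ketone with hydrazine; the carbonyl is flanked by two ortho ethers on one ring only and remains open from the side of the dimethoxyphenyl ring, so forcing conditions should suffice.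

Step 17
Reactants: 26 hydrazone of 25
Product: 29 heptamethyl ether of the target with the ring C dihydrofuran (2″R,3″R)-trans, via diazo compound 27 (not isolated), via cis-dihydrofuran isomer 28 (not isolated)
Conditions: MnO2, CH2Cl2, 0 °C, filter; Rh2(PTAD)4 (2 mol %, whichever enantiomer gives the C3″ configuration of 28), CH2Cl2, 0 °C → rt; then TFA, rt
Reagents that add atoms: none
Why: Donor–donor rhodium carbene 1,5-insertion into the benzylic C–H bond of the 4-methoxybenzyl ether on c5–O forms C2″–C3″; that bond is far more reactive than the primary C–H bonds of the methoxy group on c3, and the catalyst sets C3″ because C5 and Cα are too remote to interfere. TFA then equilibrates C2″ to trans through the 4-methoxybenzylic cation, while the ring B furan is already at its trans equilibrium.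

Step 18
Reactants: 29 heptamethyl ether of the target
Product: 30 target CNP0325907.1 (5S;αS;2″R;3″R)
Conditions: BBr3 (excess), CH2Cl2, −78 °C → rt; then MeOH, H2O
Reagents that add atoms: none
Why: Lewis acid O-demethylation of all seven aryl methyl ethers; each ether oxygen is converted early into a borate, which makes the aryl groups on Cα and C2″ poorer donors and should restrain ionisation of the benzylic C–O bonds, and no stereocentre is involved.

## Compound list

1 | 3-hydroxy-5-methoxybenzaldehyde | O=Cc1cc(O)cc(OC)c1 | starting material
2 | 3-formyl-5-methoxyphenyl acetate | CC(=O)Oc1cc(OC)cc(C=O)c1 | intermediate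
3 | 3-formyl-2-iodo-5-methoxyphenyl acetate | CC(=O)Oc1cc(OC)cc(C=O)c1I | intermediate
4 | 3-hydroxy-2-iodo-5-methoxybenzaldehyde (not isolated) | O=Cc1cc(OC)cc(O)c1I | intermediate
5 | 2-iodo-5-methoxy-3-(propan-2-yloxy)benzaldehyde | O=Cc1cc(OC)cc(OC(C)C)c1I | intermediate
6 | 2-bromo-5-methoxyphenol | COc1ccc(Br)c(O)c1 | starting material
7 | 4-methoxybenzyl chloride | COc1ccc(CCl)cc1 | starting material
8 | 1-bromo-4-methoxy-2-[(4-methoxybenzyl)oxy]benzene | COc1ccc(Br)c(OCc2ccc(OC)cc2)c1 | intermediate
9 | {4-methoxy-2-[(4-methoxybenzyl)oxy]phenyl}magnesium bromide (not isolated) | COc1ccc([Mg]Br)c(OCc2ccc(OC)cc2)c1 | intermediate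
10 | [2-iodo-5-methoxy-3-(propan-2-yloxy)phenyl]{4-methoxy-2-[(4-methoxybenzyl)oxy]phenyl}methanol, racemic | COc1ccc(C(O)c2cc(OC)cc(OC(C)C)c2I)c(OCc2ccc(OC)cc2)c1 | intermediate
11 | [2-iodo-5-methoxy-3-(propan-2-yloxy)phenyl]{4-methoxy-2-[(4-methoxybenzyl)oxy]phenyl}methanone | COc1ccc(C(=O)c2cc(OC)cc(OC(C)C)c2I)c(OCc2ccc(OC)cc2)c1 | intermediate
12 | hydrazone of 11 | COc1ccc(C(=NN)c2cc(OC)cc(OC(C)C)c2I)c(OCc2ccc(OC)cc2)c1 | intermediate
13 | 1-{diazo[2-iodo-5-methoxy-3-(propan-2-yloxy)phenyl]methyl}-4-methoxy-2-[(4-methoxybenzyl)oxy]benzene (not isolated) | COc1ccc(C(=[N+]=[N-])c2cc(OC)cc(OC(C)C)c2I)c(OCc2ccc(OC)cc2)c1 | intermediate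
14 | (2R,3R)-3-[2-iodo-5-methoxy-3-(propan-2-yloxy)phenyl]-6-methoxy-2-(4-methoxyphenyl)-2,3-dihydro-1-benzofuran, cis (not isolated) | c1cc(OC)cc2c1[C@H](c1cc(OC)cc(OC(C)C)c1I)[C@H](c1ccc(OC)cc1)O2 | intermediate
15 | (2S,3R)-3-[2-iodo-5-methoxy-3-(propan-2-yloxy)phenyl]-6-methoxy-2-(4-methoxyphenyl)-2,3-dihydro-1-benzofuran, trans | c1cc(OC)cc2c1[C@H](c1cc(OC)cc(OC(C)C)c1I)[C@@H](c1ccc(OC)cc1)O2 | intermediate
16 | [(4-methoxyphenyl)ethynyl]trimethylsilane | COc1ccc(C#C[Si](C)(C)C)cc1 | starting material
17 | (1S,11bS)-4,10-dimethoxy-1,7-bis(4-methoxyphenyl)-8-(propan-2-yloxy)-6-(trimethylsilyl)-1,11b-dihydrobenzo[6,7]cyclohepta[1,2,3-cd][1]benzofuran | COc1ccc(C2=C([Si](C)(C)C)c3cc(OC)cc4c3[C@H](c3cc(OC)cc(OC(C)C)c32)[C@@H](c2ccc(OC)cc2)O4)cc1 | intermediate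
18 | (1S,11bS)-4,10-dimethoxy-1,7-bis(4-methoxyphenyl)-8-(propan-2-yloxy)-1,11b-dihydrobenzo[6,7]cyclohepta[1,2,3-cd][1]benzofuran | COc1ccc(C2=Cc3cc(OC)cc4c3[C@H](c3cc(OC)cc(OC(C)C)c32)[C@@H](c2ccc(OC)cc2)O4)cc1 | intermediate
19 | (1S,11bS)-4,10-dimethoxy-1,7-bis(4-methoxyphenyl)-1,11b-dihydrobenzo[6,7]cyclohepta[1,2,3-cd][1]benzofuran-8-ol | COc1ccc(C2=Cc3cc(OC)cc4c3[C@H](c3cc(OC)cc(O)c32)[C@@H](c2ccc(OC)cc2)O4)cc1 | intermediate
20 | (1S,11bS)-8-hydroxy-4,10-dimethoxy-1,7-bis(4-methoxyphenyl)-1,11b-dihydrobenzo[6,7]cyclohepta[1,2,3-cd][1]benzofuran-9-carbaldehyde | COc1ccc(C2=Cc3cc(OC)cc4c3[C@H](c3cc(OC)c(C=O)c(O)c32)[C@@H](c2ccc(OC)cc2)O4)cc1 | intermediate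
21 | (1S,11bS)-4,10-dimethoxy-8-[(4-methoxybenzyl)oxy]-1,7-bis(4-methoxyphenyl)-1,11b-dihydrobenzo[6,7]cyclohepta[1,2,3-cd][1]benzofuran-9-carbaldehyde | COc1ccc(C2=Cc3cc(OC)cc4c3[C@H](c3cc(OC)c(C=O)c(OCc5ccc(OC)cc5)c32)[C@@H](c2ccc(OC)cc2)O4)cc1 | intermediate
22 | 1-bromo-3,5-dimethoxybenzene | COc1cc(Br)cc(OC)c1 | starting material
23 | (3,5-dimethoxyphenyl)magnesium bromide (not isolated) | COc1cc(OC)cc([Mg]Br)c1 | intermediate
24 | (3,5-dimethoxyphenyl){(1S,11bS)-4,10-dimethoxy-8-[(4-methoxybenzyl)oxy]-1,7-bis(4-methoxyphenyl)-1,11b-dihydrobenzo[6,7]cyclohepta[1,2,3-cd][1]benzofuran-9-yl}methanol, carbinol epimers | COc1ccc(C2=Cc3cc(OC)cc4c3[C@H](c3cc(OC)c(C(O)c5cc(OC)cc(OC)c5)c(OCc5ccc(OC)cc5)c32)[C@@H](c2ccc(OC)cc2)O4)cc1 | intermediate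
25 | (3,5-dimethoxyphenyl){(1S,11bS)-4,10-dimethoxy-8-[(4-methoxybenzyl)oxy]-1,7-bis(4-methoxyphenyl)-1,11b-dihydrobenzo[6,7]cyclohepta[1,2,3-cd][1]benzofuran-9-yl}methanone | COc1ccc(C2=Cc3cc(OC)cc4c3[C@H](c3cc(OC)c(C(=O)c5cc(OC)cc(OC)c5)c(OCc5ccc(OC)cc5)c32)[C@@H](c2ccc(OC)cc2)O4)cc1 | intermediate
26 | hydrazone of 25 | COc1ccc(C2=Cc3cc(OC)cc4c3[C@H](c3cc(OC)c(C(=NN)c5cc(OC)cc(OC)c5)c(OCc5ccc(OC)cc5)c32)[C@@H](c2ccc(OC)cc2)O4)cc1 | intermediate
27 | diazo compound from 26: the 9-[diazo(3,5-dimethoxyphenyl)methyl] analogue of 21 (not isolated) | COc1ccc(C2=Cc3cc(OC)cc4c3[C@H](c3cc(OC)c(C(=[N+]=[N-])c5cc(OC)cc(OC)c5)c(OCc5ccc(OC)cc5)c32)[C@@H](c2ccc(OC)cc2)O4)cc1 | intermediate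
28 | heptamethyl ether with the ring C dihydrofuran cis, (5S,αS,2″S,3″R) (not isolated) | COc1ccc(C2=Cc3cc(OC)cc4c3[C@H](c3cc(OC)c5c(c32)O[C@H](c2ccc(OC)cc2)[C@@H]5c2cc(OC)cc(OC)c2)[C@@H](c2ccc(OC)cc2)O4)cc1 | intermediate
29 | heptamethyl ether of the target, (5S,αS,2″R,3″R): core of 18 with c5–O and c4 closed to a trans-dihydrofuran through C2″H(4-methoxyphenyl) and C3″H(3,5-dimethoxyphenyl), methoxy on c3 | COc1ccc(C2=Cc3cc(OC)cc4c3[C@H](c3cc(OC)c5c(c32)O[C@@H](c2ccc(OC)cc2)[C@@H]5c2cc(OC)cc(OC)c2)[C@@H](c2ccc(OC)cc2)O4)cc1 | intermediate
30 | CNP0325907.1, (5S,αS,2″R,3″R)-heptaphenol | Oc1ccc(C2=Cc3cc(O)cc4c3[C@H](c3cc(O)c5c(c32)O[C@@H](c2ccc(O)cc2)[C@@H]5c2cc(O)cc(O)c2)[C@@H](c2ccc(O)cc2)O4)cc1 | target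

## Step count and least certain steps

Total: 18 steps. Longest linear sequence: 17 steps (from 1 through steps 1–3 and 5–18); step 4 is the only step off the main line.

Step 9 (key step, proposed new method). The most likely failure is that the second half of the sequence does not follow the first. After carbopalladation the vinylpalladium has to metallate b1–H through an eight-membered transition state; if this is slow it will instead be protonated (net hydroarylation of the alkyne) or isomerise about the double bond and attack the anisyl ring. A slow insertion of the doubly ortho-substituted arylpalladium into the silylalkyne would show up as simple reduction of the iodide.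

The fallback uses known chemistry only, sets out from 3 and returns at 18. It gives b1 a carbon substituent from the start, so that the ring is closed by carbonyl olefination and not by C–H functionalisation:
- Methanolysis of 3 and alkylation of the resulting phenol with 7 (K2CO3, DMF) gives 2-iodo-5-methoxy-3-[(4-methoxybenzyl)oxy]benzaldehyde F1.
- The aldehyde is masked (HC(OMe)3, PPTS, MeOH) as 1-(dimethoxymethyl)-2-iodo-5-methoxy-3-[(4-methoxybenzyl)oxy]benzene F2.
- Iodine–magnesium exchange (iPrMgCl·LiCl, 1.0 equiv, THF, −20 °C) gives {2-(dimethoxymethyl)-4-methoxy-6-[(4-methoxybenzyl)oxy]phenyl}magnesium chloride F3, which adds to 5 to give the diaryl carbinol F4.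
- Dess–Martin oxidation gives the diaryl ketone F5, and hydrazine gives its hydrazone F6.
- The sequence of step 8 (MnO2; Rh2(PTAD)4, whichever enantiomer gives F8; then wet TFA, which also unmasks the aldehyde) leads through the diazo compound F7 and the cis-dihydrobenzofuran acetal F8 to (2S,3R)-3-[2-iodo-5-methoxy-3-(propan-2-yloxy)phenyl]-6-methoxy-2-(4-methoxyphenyl)-2,3-dihydro-1-benzofuran-4-carbaldehyde F9.
- Carbonylative Suzuki–Miyaura coupling of the iodide with 4-methoxyphenylboronic acid (PdCl2(dppf), CO, K2CO3, anisole, 80 °C) gives the keto aldehyde F10.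
- Intramolecular McMurry coupling with low-valent titanium (TiCl4, Zn, pyridine, THF, reflux) joins the aldehyde carbon (C11) to the ketone carbon (C10) and gives 18.

The iodide still defines c6, so the regiochemistry of ring C is kept. The cost is seven more steps and a hydrazone formation at a more crowded ketone.

Step 16. The condensation of hydrazine with a ketone flanked by two ortho ethers may stall, and the heat needed to drive it threatens the 4-methoxybenzyl ether. The fallback sets out from 21 and returns at 26, and reaches the C=N bond without passing through the ketone. Hydroxylamine hydrochloride and pyridine in ethanol convert 21 into the aldoxime F11, which is dehydrated in the same flask with Ac2O at 90 °C to the nitrile F12. Addition of 23 (THF, reflux, CuBr cat.) and quenching with dry methanol gives the N–H ketimine F13. The ketimine, far more electrophilic than the ketone once protonated, exchanges ammonia for hydrazine (N2H4·H2O, AcOH, EtOH, 50 °C) to give 26.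

Step 18. Ionisation of the benzylic C–O bonds at Cα and C2″ by the Lewis acid, followed by ring opening, elimination towards C5 or C3″ or recombination with the wrong geometry, may outrun removal of the seven methyl groups; addition of HBr to the triarylethylene is a lesser risk. The fallback sets out from 29 and returns at 30. It replaces electrophilic dealkylation by nucleophilic dealkylation (NaSEt in excess, DMF, 140–150 °C), in which thiolate attacks the methyl carbons by SN2 and the benzylic ethers are never activated; the second methyl group of the resorcinol ring will be the slowest to leave. No new compound is made on the way.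

Step 2. Attack ortho to the methoxy group may compete with attack para to it, because all three free ring positions are flanked on both sides. The fallback sets out from 1 and returns at 4. It changes the directing element: the free phenol 1 is iodinated as its phenoxide (I2, NaHCO3, THF–H2O, 0 °C → rt), where the oxygen anion directs ortho to itself and para to the methoxy group, the same carbon as before. The phenol 4 is then alkylated as in the second half of step 3. No new compound is made on the way.

## Further compounds

F1 | step 9 | 2-iodo-5-methoxy-3-[(4-methoxybenzyl)oxy]benzaldehyde | O=Cc1cc(OC)cc(OCc2ccc(OC)cc2)c1I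
F2 | step 9 | 1-(dimethoxymethyl)-2-iodo-5-methoxy-3-[(4-methoxybenzyl)oxy]benzene | COC(OC)c1cc(OC)cc(OCc2ccc(OC)cc2)c1I
F3 | step 9 | {2-(dimethoxymethyl)-4-methoxy-6-[(4-methoxybenzyl)oxy]phenyl}magnesium chloride | COC(OC)c1cc(OC)cc(OCc2ccc(OC)cc2)c1[Mg]Cl
F4 | step 9 | {2-(dimethoxymethyl)-4-methoxy-6-[(4-methoxybenzyl)oxy]phenyl}[2-iodo-5-methoxy-3-(propan-2-yloxy)phenyl]methanol, racemic | COC(OC)c1cc(OC)cc(OCc2ccc(OC)cc2)c1C(O)c1cc(OC)cc(OC(C)C)c1I
F5 | step 9 | {2-(dimethoxymethyl)-4-methoxy-6-[(4-methoxybenzyl)oxy]phenyl}[2-iodo-5-methoxy-3-(propan-2-yloxy)phenyl]methanone | COC(OC)c1cc(OC)cc(OCc2ccc(OC)cc2)c1C(=O)c1cc(OC)cc(OC(C)C)c1I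
F6 | step 9 | hydrazone of F5 | COC(OC)c1cc(OC)cc(OCc2ccc(OC)cc2)c1C(=NN)c1cc(OC)cc(OC(C)C)c1I
F7 | step 9 | diazo compound from F6 | COC(OC)c1cc(OC)cc(OCc2ccc(OC)cc2)c1C(=[N+]=[N-])c1cc(OC)cc(OC(C)C)c1I
F8 | step 9 | (2R,3R)-4-(dimethoxymethyl)-3-[2-iodo-5-methoxy-3-(propan-2-yloxy)phenyl]-6-methoxy-2-(4-methoxyphenyl)-2,3-dihydro-1-benzofuran, cis | COC(OC)c1cc(OC)cc2c1[C@H](c1cc(OC)cc(OC(C)C)c1I)[C@H](c1ccc(OC)cc1)O2
F9 | step 9 | (2S,3R)-3-[2-iodo-5-methoxy-3-(propan-2-yloxy)phenyl]-6-methoxy-2-(4-methoxyphenyl)-2,3-dihydro-1-benzofuran-4-carbaldehyde | O=Cc1cc(OC)cc2c1[C@H](c1cc(OC)cc(OC(C)C)c1I)[C@@H](c1ccc(OC)cc1)O2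
F10 | step 9 | (2S,3S)-6-methoxy-3-[5-methoxy-2-(4-methoxybenzoyl)-3-(propan-2-yloxy)phenyl]-2-(4-methoxyphenyl)-2,3-dihydro-1-benzofuran-4-carbaldehyde | O=Cc1cc(OC)cc2c1[C@H](c1cc(OC)cc(OC(C)C)c1C(=O)c1ccc(OC)cc1)[C@@H](c1ccc(OC)cc1)O2
F11 | step 16 | oxime of 21 | COc1ccc(C2=Cc3cc(OC)cc4c3[C@H](c3cc(OC)c(C=NO)c(OCc5ccc(OC)cc5)c32)[C@@H](c2ccc(OC)cc2)O4)cc1
F12 | step 16 | (1S,11bS)-4,10-dimethoxy-8-[(4-methoxybenzyl)oxy]-1,7-bis(4-methoxyphenyl)-1,11b-dihydrobenzo[6,7]cyclohepta[1,2,3-cd][1]benzofuran-9-carbonitrile | COc1ccc(C2=Cc3cc(OC)cc4c3[C@H](c3cc(OC)c(C#N)c(OCc5ccc(OC)cc5)c32)[C@@H](c2ccc(OC)cc2)O4)cc1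
F13 | step 16 | N–H ketimine corresponding to ketone 25 | COc1ccc(C2=Cc3cc(OC)cc4c3[C@H](c3cc(OC)c(C(=N)c5cc(OC)cc(OC)c5)c(OCc5ccc(OC)cc5)c32)[C@@H](c2ccc(OC)cc2)O4)cc1
F0 | step 18 | none | none
F0 | step 2 | none | none
A1 | alternative 1 | 4-[(1S,11bS)-8,10-dihydroxy-4-methoxy-7-(4-methoxyphenyl)-1,11b-dihydrobenzo[6,7]cyclohepta[1,2,3-cd][1]benzofuran-1-yl]phenyl 2,2-dimethylpropanoate | COc1ccc(C2=Cc3cc(OC)cc4c3[C@H](c3cc(O)cc(O)c32)[C@@H](c2ccc(OC(=O)C(C)(C)C)cc2)O4)cc1
A2 | alternative 1 | 4-{(1R)-2-(3,5-dihydroxyphenyl)-2-hydroxy-1-[3-methoxy-5-[(4-methoxyphenyl)ethynyl]phenoxy]ethyl}phenyl 2,2-dimethylpropanoate, carbinol epimers | COc1ccc(C#Cc2cc(OC)cc(O[C@H](c3ccc(OC(=O)C(C)(C)C)cc3)C(O)c3cc(O)cc(O)c3)c2)cc1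
A3 | alternative 2 | methyl (2S,3S)-6-methoxy-2-(4-methoxyphenyl)-4-{[(trifluoromethyl)sulfonyl]oxy}-2,3-dihydro-1-benzofuran-3-carboxylate, trans | FC(F)(F)S(=O)(=O)Oc1cc(OC)cc2c1[C@H](C(=O)OC)[C@@H](c1ccc(OC)cc1)O2
A4 | alternative 2 | (2S)-7-methoxy-2-(4-methoxyphenyl)-4-oxo-3,4-dihydro-2H-chromen-5-yl trifluoromethanesulfonate | FC(F)(F)S(=O)(=O)Oc1cc(OC)cc2c1C(=O)C[C@@H](c1ccc(OC)cc1)O2
A5 | alternative 2 | (2S)-naringenin | O=C1C[C@@H](c2ccc(O)cc2)Oc2cc(O)cc(O)c12
A6 | alternative 3 | heptamethyl ether of the target, identical with 29 | COc1ccc(C2=Cc3cc(OC)cc4c3[C@H](c3cc(OC)c5c(c32)O[C@@H](c2ccc(OC)cc2)[C@@H]5c2cc(OC)cc(OC)c2)[C@@H](c2ccc(OC)cc2)O4)cc1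
A7 | alternative 3 | diaryldiazomethane identical with 27 | COc1ccc(C2=Cc3cc(OC)cc4c3[C@H](c3cc(OC)c(C(=[N+]=[N-])c5cc(OC)cc(OC)c5)c(OCc5ccc(OC)cc5)c32)[C@@H](c2ccc(OC)cc2)O4)cc1
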